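## The problem

The target is a γ-butyrolactone (O1, C2 carbonyl, C3, C4, C5) with two aryl groups. Ring B (4-hydroxy-3-methoxyphenyl) hangs from C4 through a CH2 group. Ring A (3-hydroxy-4,5-dimethoxyphenyl) is joined to C3 through an exocyclic double bond of (E) geometry, with the aryl group on the side of C4 and away from the carbonyl.

C4 (R) is the only stereocentre. No neighbouring centre can direct it, so a catalyst or reagent has to set it. Its hydrogen is allylic and vinylogously α to the lactone carbonyl once the exocyclic alkene is present, so base or long heating late in the route could racemise it or move the double bond into the ring.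

Both phenols are free and electron-rich, and the alkylidene lactone is a Michael acceptor. The last operations should therefore be neutral and few.

Ring A carries three adjacent oxygens, and only an outer one is a free OH. Differentiating them on a pyrogallol or gallate precursor is awkward. With ring A numbered C1' (side chain) to C6', the sequence C3'(OH)–C4'(OMe)–C5'(OMe)–C6'(H) is that of dimethyl squarate in which one carbonyl has been reduced to CH. The remaining carbonyl carbon can become C3', the two enol ether carbons C4' and C5', and the CH carbon C6'. C1' and C2' can come from a 1,1-disubstituted alkene. This lets ring A be built last, by benzannulation on a finished, enantiopure lactone.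

## Retrosynthesis

**Ring A.** The first cut goes through two bonds of ring A, C1'–C6' and C2'–C3'. It turns target 18 into 4-chloro-2,3-dimethoxycyclobut-2-en-1-one 14 and the 2-stannyl diene 11. In the forward direction the Stille product 15 opens to the dienylketene 16, closes to the cyclohexadienone 17 and tautomerises to 18.
- The neighbouring cut, through the exocyclic C3=CH bond to a ring A benzaldehyde, is the conventional one. It needs a differentiated trioxygenated aldehyde and leaves two protecting groups to remove at the end. It is kept as the fallback.
- The ring A cut fixes the OH/OMe/OMe pattern by connectivity, delivers the free phenol directly and leaves no step after it.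
- The precursors are simpler by a whole arene: 14 has four ring carbons and 11 is a lactone with a three-carbon arm.
- The forward reaction must couple an α-substituted alkenylstannane with a labile chloride without base, tolerate the ring B phenol, and ring-expand at a temperature that leaves C4 and the (E)-alkene alone.

**The chloride.** 14 is cut at C–Cl to the alcohol 13, and 13 at its carbinol C–H to dimethyl squarate 12. Squarate already carries both methoxy groups and both oxygenated carbons in the right order. The alternative, dichloroketene plus a dialkoxyalkyne, has no practical alkyne partner. The forward steps are a mono-reduction of one carbonyl and a substitution that must not ionise C4 of the cyclobutenone.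

**The stannane.** In 11 the C–Sn bond is cut, leading to the terminal enyne 10. Hydrostannation puts tin on last, so no vinyl metal has to pass through enolate chemistry. 10 is the doubly desilylated form of 9: the alkyne C–Si and phenol O–Si bonds are cut together. The phenol protection needed early therefore leaves before tin arrives, and nothing has to be removed after the key step. The forward reactions need internal regioselectivity in the hydrostannation and a buffered fluoride source.

**The exocyclic alkene.** The C3=CH bond of 9 is cut to the (R)-lactone 5 and 3-(trimethylsilyl)propynal 6, through aldol 7 and mesylate 8. An aldol condensation is preferred over a phosphorus-based olefination because 5 needs no prior functionalisation at C3. 5 is simpler by the whole unsaturated arm. The forward step must give the (E)-isomer and must not disturb C4.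

**The lactone and C4.** 5 is cut at the O1–C5 bond by removing the ring oxygen, which gives cyclobutanone 4. C4 becomes the prochiral carbon of a symmetric ketone, so the stereocentre can be set by catalytic desymmetrisation. 4 is cut through two ring bonds to the alkene 2 and dichloroketene, by way of the dichloroketone 3. 2 is the silyl ether of eugenol 1. Eugenol supplies ring B with its oxygen pattern, the benzylic CH2, C4 and one flanking ring carbon. The forward sequence needs only a regioselective [2+2] cycloaddition, a dechlorination and an enantioselective Baeyer–Villiger oxidation.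

## Roads not taken

**Alternative 1:** The cut is made around C4, through C3–C4 and the bond from the benzylic CH2 to ring B.
- Forward key step: the alkenyllithium from the (Z)-alkenyl bromide A2 would add to vinylboronic acid pinacol ester A4. The arylpalladium species from the ring B triflate A3, on a chiral bisphosphine–palladium catalyst, would then trigger a 1,2-shift of the alkenyl group from boron to carbon. The product is the allylic boronate A1 with C4 set.
- Merits: three fragments of similar size are joined in one step, C4 is set by a catalyst, the alkene geometry comes from a stereodefined bromide, and either ring could be varied freely.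
- Weak points: A1 carries boron where C5 must stand. A one-carbon homologation at boron, oxidation, desilylation, oxidation of the allylic alcohol to the acid level with lactonisation, and removal of two methoxymethyl ethers still separate A1 from the target. Alkenyl groups are the less reliable migrating groups in this coupling. A1 is a secondary allylic boronate and could undergo a 1,3-boron shift that would scramble both C4 and the alkene.
- Comparison: this road is more modular than the chosen one and sets C4 at a later, more convergent point. The chosen plan sets against it a stereocentre fixed on a simple ketone, no redox or protecting-group work after its key step, and a ring A whose oxygen pattern needs no differentiation.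

**Alternative 2:** The cut is the O1–C5 bond of the lactone.
- Forward key step: the carboxylic acid of the oxetanyl acrylic acid A6 would open one of the two enantiotopic oxetane CH2–O bonds under a chiral Brønsted acid. This closes the lactone, sets C4 and releases the other arm as the CH2OH group of A5.
- Merits: one catalytic step forms the ring and the stereocentre from an achiral precursor, and the (E)-arylidene unit is in place from the start.
- Weak points: acids that carry an oxetane tend to lactonise without a catalyst, which would erode the enantioselectivity. A5 has CH2OH where the target has CH2–ring B. Activating that carbon for an sp3–sp2 coupling puts a leaving group β to the vinylogously acidic C4–H and invites elimination. The ring A phenol still needs protection and deprotection.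
- Comparison: the desymmetrisation of a four-membered ring is conceptually equal to the Baeyer–Villiger step of the chosen plan, and if the aryl coupling worked this road would be no longer. The chosen plan sets against it that ring B and its CH2 are present from the first step, so no C–C bond has to be made next to C4 after the stereocentre exists.

**Alternative 3:** The cut goes through the aryl–CH bond to ring A and through C3–C4.
- Forward key step: the arylrhodium species from boronic acid A9 would add across the alkyne of the cinnamyl propiolate A8. The alkenylrhodium would close onto the cinnamyl alkene, and protonolysis would leave the benzylic CH2. The product A7 is the bis(silyl) ether of the target.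
- Merits: lactone ring, stereocentre and arylidene unit form in one step, syn addition gives the (E) geometry, and one desilylation finishes the synthesis. This is clearly the shortest road.
- Weak points: after aryl addition to a propiolate, rhodium sits α to the ester and is usually protonated before it can add to an unactivated styrene. The ester tether prefers the conformation that keeps alkyne and alkene apart. The benzylic alkylrhodium has a β-hydrogen at C4 and can eliminate instead of being protonated. The enantioselectivity at C4 would rest on the same uncertain cyclisation.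
- Comparison: in step count this road is better. The chosen plan sets against it that its uncertainty is confined to one step at the very end, that the stereocentre and alkene geometry are secured beforehand by established reaction types, and that a failure of the key step leaves the advanced lactone 5 usable for the fallback.

Key step: step 11

## Route

Remark on the chemistry: 3, 13 and 14 are racemic and 15 is a pair of epimers at the cyclobutenone carbon. None of these centres survives into a later isolated compound. The ligand antipode in step 4 is assumed to be the one that delivers the (R)-lactone.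

Step 1
Reactants: 1 eugenol (4-allyl-2-methoxyphenol)
Product: 2 tert-butyl(4-allyl-2-methoxyphenoxy)dimethylsilane
Conditions: TBSCl, imidazole, DMF, rt
Reagents that add atoms: tert-butyldimethylsilyl chloride, CC(C)(C)[Si](C)(C)Cl
Why: Standard silylation of a phenol; the free OH would be acylated by trichloroacetyl chloride in step 2 and would consume base in step 5.

Step 2
Reactants: 2 tert-butyl(4-allyl-2-methoxyphenoxy)dimethylsilane
Product: 3 2,2-dichloro-3-[4-(tert-butyldimethylsilyloxy)-3-methoxybenzyl]cyclobutan-1-one (racemic)
Conditions: Cl3CCOCl, Zn–Cu couple, POCl3, Et2O, reflux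
Reagents that add atoms: trichloroacetyl chloride (source of dichloroketene), ClC(=O)C(Cl)(Cl)Cl
Why: [2+2] cycloaddition of dichloroketene, made in the flask by zinc dechlorination, to a terminal alkene; the carbonyl carbon bonds to the terminal CH2 and the CCl2 carbon to the substituted carbon, as is usual for allylarenes. The new centre is racemic and ceases to be a stereocentre in step 3.

Step 3
Reactants: 3 2,2-dichloro-3-[4-(tert-butyldimethylsilyloxy)-3-methoxybenzyl]cyclobutan-1-one
Product: 4 3-[4-(tert-butyldimethylsilyloxy)-3-methoxybenzyl]cyclobutan-1-one
Conditions: Zn dust, AcOH, rt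
Reagents that add atoms: none
Why: Reductive removal of both α-chlorines by zinc in acetic acid, the usual follow-up to a dichloroketene cycloaddition; the aryl silyl ether is stable to these conditions and the product is a symmetric, prochiral ketone.

Step 4
Reactants: 4 3-[4-(tert-butyldimethylsilyloxy)-3-methoxybenzyl]cyclobutan-1-one
Product: 5 (R)-4-[4-(tert-butyldimethylsilyloxy)-3-methoxybenzyl]dihydrofuran-2(3H)-one
Conditions: Sc(OTf)3 (5 mol%), chiral N,N'-dioxide ligand (6 mol%), mCPBA, EtOAc, −20 °C
Reagents that add atoms: 3-chloroperbenzoic acid, OOC(=O)c1cccc(Cl)c1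
Why: Catalytic asymmetric Baeyer–Villiger desymmetrisation of a 3-substituted cyclobutanone; the chiral scandium Lewis acid binds the ketone and selects which of the two enantiotopic CH2 groups migrates in the peracid adduct, which sets C4. The enantiomeric purity can be raised by crystallising a later intermediate if needed.

Step 5
Reactants: 5 (R)-4-[4-(tert-butyldimethylsilyloxy)-3-methoxybenzyl]dihydrofuran-2(3H)-one; 6 3-(trimethylsilyl)propynal
Product: 7 (3S,4R)-4-[4-(tert-butyldimethylsilyloxy)-3-methoxybenzyl]-3-[1-hydroxy-3-(trimethylsilyl)prop-2-yn-1-yl]dihydrofuran-2(3H)-one (3,4-trans, both carbinol epimers)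
Conditions: LiN(iPr)2, THF, −78 °C; then 6, −78 °C
Reagents that add atoms: none
Why: Aldol addition of the lithium enolate of 5 to a non-enolisable ynal; the electrophile approaches anti to the C4 benzyl group, and both new centres are removed in step 6, so their ratio does not matter. C4 is not touched by kinetic deprotonation at C3.

Step 6
Reactants: 7 (3S,4R)-4-[4-(tert-butyldimethylsilyloxy)-3-methoxybenzyl]-3-[1-hydroxy-3-(trimethylsilyl)prop-2-yn-1-yl]dihydrofuran-2(3H)-one
Product: 9 (R,E)-4-[4-(tert-butyldimethylsilyloxy)-3-methoxybenzyl]-3-[3-(trimethylsilyl)prop-2-yn-1-ylidene]dihydrofuran-2(3H)-one, via mesylate 8 (not isolated)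
Conditions: MsCl, Et3N, CH2Cl2, 0 °C; then DBU, 0 °C to rt
Reagents that add atoms: none
Why: Mesylation and E1cB elimination, the standard dehydration of lactone aldols; the enolate-like transition state should favour the (E)-alkene with the slim alkynyl group anti to the carbonyl, and any (Z)-isomer is removed by chromatography. Brief exposure to DBU at low temperature limits deprotonation at C4.

Step 7
Reactants: 9 (R,E)-4-[4-(tert-butyldimethylsilyloxy)-3-methoxybenzyl]-3-[3-(trimethylsilyl)prop-2-yn-1-ylidene]dihydrofuran-2(3H)-one
Product: 10 (R,E)-4-(4-hydroxy-3-methoxybenzyl)-3-(prop-2-yn-1-ylidene)dihydrofuran-2(3H)-one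
Conditions: Bu4NF, AcOH, THF, 0 °C
Reagents that add atoms: none
Why: Fluoride cleaves both the aryl silyl ether and the alkynyl C–Si bond; acetic acid buffering keeps phenoxide and acetylide from adding to the conjugated acceptor and protects the C4–H.

Step 8
Reactants: 10 (R,E)-4-(4-hydroxy-3-methoxybenzyl)-3-(prop-2-yn-1-ylidene)dihydrofuran-2(3H)-one
Product: 11 (R,E)-4-(4-hydroxy-3-methoxybenzyl)-3-[2-(tributylstannyl)prop-2-en-1-ylidene]dihydrofuran-2(3H)-one
Conditions: Bu3SnH (slow addition), PdCl2(PPh3)2 (2 mol%), THF, 0 °C
Reagents that add atoms: tributyltin hydride, CCCC[SnH](CCCC)CCCC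
Why: Palladium-catalysed syn hydrostannation of a terminal alkyne; in this vinylogous ynoate the terminal carbon is the electrophilic end, so hydrogen should go there and tin to the internal carbon, as with ynoates and conjugated enynes. The phenol and the lactone are tolerated.

Step 9
Reactants: 12 dimethyl squarate (3,4-dimethoxycyclobut-3-ene-1,2-dione)
Product: 13 4-hydroxy-2,3-dimethoxycyclobut-2-en-1-one (racemic)
Conditions: LiAlH(OtBu)3, THF, −78 °C; pH 7 buffer work-up
Reagents that add atoms: none
Why: 1,2-Reduction of one carbonyl of a dialkyl squarate by a hindered hydride, a known entry to 4-hydroxycyclobutenones; the neutral work-up avoids the acid-induced collapse to the semisquarate.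

Step 10
Reactants: 13 4-hydroxy-2,3-dimethoxycyclobut-2-en-1-one
Product: 14 4-chloro-2,3-dimethoxycyclobut-2-en-1-one (racemic, used at once)
Conditions: PPh3, CCl4, CH2Cl2, 0 °C
Reagents that add atoms: carbon tetrachloride, ClC(Cl)(Cl)Cl
Why: Appel chlorination under neutral conditions; displacement of the oxyphosphonium group by chloride at the α-keto carbon avoids free acid, and attack at the electron-rich enol ether carbon is electronically disfavoured.

Step 11
Reactants: 11 (R,E)-4-(4-hydroxy-3-methoxybenzyl)-3-[2-(tributylstannyl)prop-2-en-1-ylidene]dihydrofuran-2(3H)-one; 14 4-chloro-2,3-dimethoxycyclobut-2-en-1-one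
Product: 18 (R,E)-4-(4-hydroxy-3-methoxybenzyl)-3-(3-hydroxy-4,5-dimethoxybenzylidene)dihydrofuran-2(3H)-one, via dienylcyclobutenone 15 (not isolated), via dienylketene 16 (not isolated), via cyclohexadienone 17 (not isolated)
Conditions: Pd2(dba)3 (2.5 mol%), P(2-furyl)3 (10 mol%), dioxane, 50 °C; then 100 °C
Reagents that add atoms: none
Why: Proposed new method: zerovalent palladium formed from Pd2(dba)3 and tri(2-furyl)phosphine should insert into the allylic, α-keto C–Cl bond of 14, the alkenyl group of 11 is then transferred from tin to divalent palladium, and reductive elimination joins the stannane carbon (future C1') to the CHCl carbon (future C6') to give 15 as a pair of epimers at a centre that is erased in the next event. At 100 °C the cyclobutenone should undergo thermal conrotatory 4π ring opening to the vinylketene 16; opening with the dienyl arm turned outward is unproductive but reversible, so the material drains through the inward rotamer. In 16 the ketene C=C, the former ring alkene and the C=CH2 unit form a hexatriene, and a thermal disrotatory 6π electrocyclisation between the ketene carbon and the CH2 terminus closes the six-membered carbocycle of ring A (bond C2'–C3') as cyclohexadienone 17, which tautomerises to the phenol. The closest known reaction type is the Stille coupling of alkyl- or aryl-substituted 4-chlorocyclobut-2-enones with alkenylstannanes followed by thermal ring expansion to phenols; it has not been shown for a 2,3-dialkoxy chloride or for a 2-stannyl-1,3-diene. No stereocentre is formed in the product, and C4 and the (E)-alkene are spectators under neutral, base-free conditions. Regiochemistry needs no control, because the exocyclic alkene at C3 is cross-conjugated at C1' and cannot join the triene, so the only closure available places OH, OMe, OMe and the side chain as in the target. What is needed is a favourable order of rates, coupling before ionisation of the chloride and ring closure of the ketene before its capture by a phenol; the weakly bound phosphine, the absence of base and the intramolecular 6π closure are relied on for that.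

## Compound list

1 | eugenol (4-allyl-2-methoxyphenol) | C=CCc1ccc(O)c(OC)c1 | starting material
2 | tert-butyl(4-allyl-2-methoxyphenoxy)dimethylsilane | C=CCc1ccc(O[Si](C)(C)C(C)(C)C)c(OC)c1 | intermediate
3 | 2,2-dichloro-3-[4-(tert-butyldimethylsilyloxy)-3-methoxybenzyl]cyclobutan-1-one (racemic) | COc1cc(CC2CC(=O)C2(Cl)Cl)ccc1O[Si](C)(C)C(C)(C)C | intermediate
4 | 3-[4-(tert-butyldimethylsilyloxy)-3-methoxybenzyl]cyclobutan-1-one | COc1cc(CC2CC(=O)C2)ccc1O[Si](C)(C)C(C)(C)C | intermediate
5 | (R)-4-[4-(tert-butyldimethylsilyloxy)-3-methoxybenzyl]dihydrofuran-2(3H)-one | COc1cc(C[C@H]2COC(=O)C2)ccc1O[Si](C)(C)C(C)(C)C | intermediate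
6 | 3-(trimethylsilyl)propynal | C[Si](C)(C)C#CC=O | starting material
7 | (3S,4R)-4-[4-(tert-butyldimethylsilyloxy)-3-methoxybenzyl]-3-[1-hydroxy-3-(trimethylsilyl)prop-2-yn-1-yl]dihydrofuran-2(3H)-one (both carbinol epimers) | COc1cc(C[C@H]2COC(=O)[C@@H]2C(O)C#C[Si](C)(C)C)ccc1O[Si](C)(C)C(C)(C)C | intermediate
8 | methanesulfonate of 7 (not isolated) | COc1cc(C[C@H]2COC(=O)[C@@H]2C(OS(C)(=O)=O)C#C[Si](C)(C)C)ccc1O[Si](C)(C)C(C)(C)C | intermediate
9 | (R,E)-4-[4-(tert-butyldimethylsilyloxy)-3-methoxybenzyl]-3-[3-(trimethylsilyl)prop-2-yn-1-ylidene]dihydrofuran-2(3H)-one | COc1cc(C[C@H]2COC(=O)/C2=C/C#C[Si](C)(C)C)ccc1O[Si](C)(C)C(C)(C)C | intermediate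
10 | (R,E)-4-(4-hydroxy-3-methoxybenzyl)-3-(prop-2-yn-1-ylidene)dihydrofuran-2(3H)-one | COc1cc(C[C@H]2COC(=O)/C2=C/C#C)ccc1O | intermediate
11 | (R,E)-4-(4-hydroxy-3-methoxybenzyl)-3-[2-(tributylstannyl)prop-2-en-1-ylidene]dihydrofuran-2(3H)-one | COc1cc(C[C@H]2COC(=O)/C2=C/C(=C)[Sn](CCCC)(CCCC)CCCC)ccc1O | intermediate
12 | dimethyl squarate (3,4-dimethoxycyclobut-3-ene-1,2-dione) | COC1=C(OC)C(=O)C1=O | starting material
13 | 4-hydroxy-2,3-dimethoxycyclobut-2-en-1-one (racemic) | COC1=C(OC)C(O)C1=O | intermediate
14 | 4-chloro-2,3-dimethoxycyclobut-2-en-1-one (racemic) | COC1=C(OC)C(Cl)C1=O | intermediate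
15 | (R,E)-3-[2-(2,3-dimethoxy-4-oxocyclobut-2-en-1-yl)prop-2-en-1-ylidene]-4-(4-hydroxy-3-methoxybenzyl)dihydrofuran-2(3H)-one (both epimers at the cyclobutenone carbon; not isolated) | COc1cc(C[C@H]2COC(=O)/C2=C/C(=C)C3C(OC)=C(OC)C3=O)ccc1O | intermediate
16 | (3E)-2,3-dimethoxy-5-{(E)-[(R)-4-(4-hydroxy-3-methoxybenzyl)-2-oxodihydrofuran-3(2H)-ylidene]methyl}hexa-1,3,5-trien-1-one (dienylketene, dienyl arm cis to the ketene carbon; not isolated) | COc1cc(C[C@H]2COC(=O)/C2=C/C(=C)/C=C(OC)\C(OC)=C=O)ccc1O | intermediate
17 | 2,3-dimethoxy-5-{(E)-[(R)-4-(4-hydroxy-3-methoxybenzyl)-2-oxodihydrofuran-3(2H)-ylidene]methyl}cyclohexa-2,4-dien-1-one (not isolated) | COc1cc(C[C@H]2COC(=O)/C2=C/C3=CC(OC)=C(OC)C(=O)C3)ccc1O | intermediate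
18 | (R,E)-4-(4-hydroxy-3-methoxybenzyl)-3-(3-hydroxy-4,5-dimethoxybenzylidene)dihydrofuran-2(3H)-one | COc1cc(C[C@H]2COC(=O)/C2=C/c2cc(O)c(OC)c(OC)c2)ccc1O | target

## Step count and risk

Total: 11 steps. Longest linear sequence: 9 steps (steps 1 to 8, then step 11). The squarate branch contributes steps 9 and 10. Step 11 is the only step that carries the label of a proposed new method.

**Step 11 (key step).**
- What may go wrong: the chloride may ionise and lose methyl chloride to the semisquarate faster than palladium inserts. Transmetalation of the hindered α-substituted stannane may be slow, so that protodestannylation by the phenol or homocoupling takes over. The ketene may be captured between molecules by a phenol before it cyclises.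
- Fallback (known chemistry), from 5 back to 18: commercial 3-hydroxy-4,5-dimethoxybenzaldehyde F1 is silylated (TBSCl, imidazole) to 3-(tert-butyldimethylsilyloxy)-4,5-dimethoxybenzaldehyde F2. The lithium enolate of 5 is added to it to give the aldol adduct F3. This is converted to its mesylate F4 and eliminated with DBU to the bis(silyl) ether F5. Buffered Bu4NF then removes both silyl groups and gives 18. This gives up the late benzannulation for the classical arylidene condensation and carries ring A in from a pre-formed arene.

**Step 10.**
- What may go wrong: the activated alcohol or the chloride may collapse through ionisation at the cyclobutenone C4 and loss of a methyl group, or through allylic transposition of chloride, before it can be used.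
- Fallback, from 13 back to 15 (and from there to 18 under the thermal part of step 11): the alcohol is acetylated (Ac2O, pyridine) to 2,3-dimethoxy-4-oxocyclobut-2-en-1-yl acetate F6. This less easily ionised allylic ester is used as the electrophile with 11 under Pd2(dba)3, tri(2-furyl)phosphine and LiCl in DMF. The C–C bond is then formed from an allylic acetate instead of a chloride.

**Step 8.**
- What may go wrong: tin may be delivered to the terminal carbon, giving the linear (E)-stannane, or the hydride may reduce the conjugated system.
- Fallback, from 10 back to 11: palladium-catalysed addition of hexabutylditin (Pd(PPh3)4, THF, reflux) gives the (Z)-2,3-bis(tributylstannyl) diene F7. One equivalent of anhydrous HCl in Et2O at low temperature then removes the terminal tin selectively, because protonation at the terminal carbon gives the more stabilised cation. The 2-stannyl diene 11 remains, with regiochemistry fixed by the order of events and not by the catalyst.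

**Step 4.**
- What may go wrong: the catalyst may discriminate poorly between the two enantiotopic migrating CH2 groups, since the benzyl substituent is remote from the carbonyl and flexible.
- Fallback, from 2 back to 5: hydroboration–oxidation of 2 (9-BBN, then NaBO3·4H2O) gives 3-[4-(tert-butyldimethylsilyloxy)-3-methoxyphenyl]propan-1-ol F8. It is converted to the diazoacetate F9 with the p-toluenesulfonylhydrazone of glyoxylic acid chloride, N,N-dimethylaniline and then Et3N. Dirhodium tetrakis[methyl 2-oxo-1-(3-phenylpropanoyl)imidazolidine-4-carboxylate], Rh2(MPPIM)4, in the enantiomeric form that gives the (R)-lactone, then inserts the carbene into the C–H bond β to the ester oxygen and closes 5 directly. C4 is then set by C–H insertion instead of oxygen insertion.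

## Further compounds

F1 | step 11 | 3-hydroxy-4,5-dimethoxybenzaldehyde | COc1cc(C=O)cc(O)c1OC
F2 | step 11 | 3-(tert-butyldimethylsilyloxy)-4,5-dimethoxybenzaldehyde | COc1cc(C=O)cc(O[Si](C)(C)C(C)(C)C)c1OC
F3 | step 11 | (3S,4R)-4-[4-(tert-butyldimethylsilyloxy)-3-methoxybenzyl]-3-{[3-(tert-butyldimethylsilyloxy)-4,5-dimethoxyphenyl](hydroxy)methyl}dihydrofuran-2(3H)-one (both carbinol epimers) | COc1cc(C[C@H]2COC(=O)[C@@H]2C(O)c2cc(O[Si](C)(C)C(C)(C)C)c(OC)c(OC)c2)ccc1O[Si](C)(C)C(C)(C)C
F4 | step 11 | methanesulfonate of F3 | COc1cc(C[C@H]2COC(=O)[C@@H]2C(OS(C)(=O)=O)c2cc(O[Si](C)(C)C(C)(C)C)c(OC)c(OC)c2)ccc1O[Si](C)(C)C(C)(C)C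
F5 | step 11 | (R,E)-4-[4-(tert-butyldimethylsilyloxy)-3-methoxybenzyl]-3-[3-(tert-butyldimethylsilyloxy)-4,5-dimethoxybenzylidene]dihydrofuran-2(3H)-one | COc1cc(C[C@H]2COC(=O)/C2=C/c2cc(O[Si](C)(C)C(C)(C)C)c(OC)c(OC)c2)ccc1O[Si](C)(C)C(C)(C)C
F6 | step 10 | 2,3-dimethoxy-4-oxocyclobut-2-en-1-yl acetate (racemic) | COC1=C(OC)C(OC(C)=O)C1=O
F7 | step 8 | (R)-3-[(1E,2Z)-2,3-bis(tributylstannyl)prop-2-en-1-ylidene]-4-(4-hydroxy-3-methoxybenzyl)dihydrofuran-2(3H)-one | COc1cc(C[C@H]2COC(=O)/C2=C/C(=C/[Sn](CCCC)(CCCC)CCCC)[Sn](CCCC)(CCCC)CCCC)ccc1O
F8 | step 4 | 3-[4-(tert-butyldimethylsilyloxy)-3-methoxyphenyl]propan-1-ol | COc1cc(CCCO)ccc1O[Si](C)(C)C(C)(C)C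
F9 | step 4 | 3-[4-(tert-butyldimethylsilyloxy)-3-methoxyphenyl]propyl diazoacetate | COc1cc(CCCOC(=O)C=[N+]=[N-])ccc1O[Si](C)(C)C(C)(C)C
A1 | alternative 1 | (R,E)-tert-butyl{[2-{2-[3-methoxy-4-(methoxymethoxy)phenyl]-1-(4,4,5,5-tetramethyl-1,3,2-dioxaborolan-2-yl)ethyl}-3-[3,4-dimethoxy-5-(methoxymethoxy)phenyl]prop-2-en-1-yl]oxy}dimethylsilane (secondary allylic pinacol boronate) | COc1cc(C[C@H](/C(CO[Si](C)(C)C(C)(C)C)=C\c2cc(OCOC)c(OC)c(OC)c2)B2OC(C)(C)C(C)(C)O2)ccc1OCOC
A2 | alternative 1 | (Z)-{[2-bromo-3-[3,4-dimethoxy-5-(methoxymethoxy)phenyl]prop-2-en-1-yl]oxy}(tert-butyl)dimethylsilane | CC(C)(C)[Si](C)(C)OC/C(Br)=C/c1cc(OCOC)c(OC)c(OC)c1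
A3 | alternative 1 | 3-methoxy-4-(methoxymethoxy)phenyl trifluoromethanesulfonate | COCOc1ccc(OS(=O)(=O)C(F)(F)F)cc1OC
A4 | alternative 1 | vinylboronic acid pinacol ester | C=CB1OC(C)(C)C(C)(C)O1
A5 | alternative 2 | (S,E)-4-(hydroxymethyl)-3-[3-(methoxymethoxy)-4,5-dimethoxybenzylidene]dihydrofuran-2(3H)-one | OC[C@H]1COC(=O)/C1=C/c1cc(OCOC)c(OC)c(OC)c1
A6 | alternative 2 | (E)-3-[3-(methoxymethoxy)-4,5-dimethoxyphenyl]-2-(oxetan-3-yl)prop-2-enoic acid | OC(=O)/C(=C/c1cc(OCOC)c(OC)c(OC)c1)C1COC1
A7 | alternative 3 | (R,E)-4-[4-(tert-butyldimethylsilyloxy)-3-methoxybenzyl]-3-[3-(tert-butyldimethylsilyloxy)-4,5-dimethoxybenzylidene]dihydrofuran-2(3H)-one | COc1cc(C[C@H]2COC(=O)/C2=C/c2cc(O[Si](C)(C)C(C)(C)C)c(OC)c(OC)c2)ccc1O[Si](C)(C)C(C)(C)C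
A8 | alternative 3 | (E)-3-[4-(tert-butyldimethylsilyloxy)-3-methoxyphenyl]prop-2-en-1-yl propiolate | C#CC(=O)OC/C=C/c1ccc(O[Si](C)(C)C(C)(C)C)c(OC)c1
A9 | alternative 3 | [3-(tert-butyldimethylsilyloxy)-4,5-dimethoxyphenyl]boronic acid | OB(O)c1cc(O[Si](C)(C)C(C)(C)C)c(OC)c(OC)c1
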